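The data come from a simulation on assumed constants; noise was put on by code.

In this closed flask the charge is conserved: starting material, target, both isomers and quenched substrate always add up to it, and each unit of protic impurity can carry one unit of starting material into quenched substrate. You have two earlier runs, and you must decide whether the next flask has to be freed of protic impurity.

the same everywhere: starting material 0.10 M; catalyst 0.058 mol%
- autumn: protic impurity 0.61 mM; run made earlier
- noon: protic impurity 8.1 mM; run made earlier
- north-west: protic impurity 0.500 mM; time 6.0 h
- south-east: protic impurity 1.00 mM; time 6.0 h
- north-east: protic impurity 2.00 mM; time 6.0 h
- south: protic impurity 4.00 mM; time 6.0 h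
- south-west: protic impurity 8.00 mM; time 6.0 h

- autumn (time / h: target / %): 0.333: 4.2; 0.667: 5.9; 1.33: 8.2; 2.00: 10.7; 4.00: 13.2
- noon (time / h: target / %): 0.333: 2.8; 0.667: 5.8; 1.33: 9.2; 2.00: 10.2; 4.00: 12.4

(readings scatter by 0.5 percentage points)

* amount of target at the end, in percent of the starting material charged for north-west, south-east, north-east, south, south-west, in this order
* the course of these numbers from the first flask to the last (falls all the way / falls, then rises / rises, then falls / rises all the way / hardly changes)

- what may be going on: isomer of the product B + catalyst <-> starting material + catalyst; starting material + catalyst <-> target + catalyst; target + catalyst <-> isomer of the product A + catalyst; starting material + protic impurity -> quenched substrate; isomer of the product A <-> isomer of the product B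
- "hardly changes" means that all values lie within two and a half points (for a concentration: within two and a half percent of the largest)

The equations return the catalyst unchanged, so at a fixed 0.058 mol% each catalysed step would be pseudo-first-order in what it consumes, if its rate follows its equation, and the step between the isomers would be first-order on the same condition. If the quench also ends well before the reading, every amount except quenched substrate scales with the part of the charge that the impurity leaves. Call this the usable share, one minus the impurity as a fraction of the charge: 99.5% in north-west and 92.0% in south-west.

The earlier runs allow a test. At 4.00 h, the noon reading over the autumn reading is 0.939, while their usable shares give 0.925. The two readings differ by 0.8 percentage points, and each is good to 0.5 points, so they do not contradict the usable share, but with that scatter they do not prove it either.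

South-west over north-west should be 0.925. Applied to the autumn reading of 13.2% at 4.00 h, the latest level read, that is a fall of about 0.99 points along the row. I would therefore expect a flat row and leave the impurity as charged in the next flask. I reckon this fall without fixing a level.

The forecast does give levels: 14%, 13.9%, 13.8%, 13.5% and 13%, a course that hardly changes, reached by “Scaling by the substrate remaining”.

The flasks give 13.5%, 13.5%, 13.3%, 13.1% and 12.5%, a course that hardly changes.

    isomer of the product B + catalyst ⇌ starting material + catalyst, rate k1*[catalyst]*[isomer of the product B] forward; the back reaction follows from the equilibrium constant (k = 700 L mol⁻¹ h⁻¹)
    starting material + catalyst ⇌ target + catalyst, rate k2*[starting material]*[catalyst] forward; the back reaction follows from the equilibrium constant (K = 0.230, k = 3100 L mol⁻¹ h⁻¹)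
    target + catalyst ⇌ isomer of the product A + catalyst, rate k3*[catalyst]*[target] forward; the back reaction follows from the equilibrium constant (K = 0.640, k = 86000 L mol⁻¹ h⁻¹)
    starting material + protic impurity → quenched substrate (k = 100 L mol⁻¹ h⁻¹)
    isomer of the product A ⇌ isomer of the product B (K = 2.30, k = 0.330 h⁻¹)

South-west over north-west is 0.926, against 0.925 from the usable shares. In north-west, the relaxation half-life of starting material and target by their step alone, both ways together, is 0.721 h at 6.00 h, shorter than the 6.0 h of the run, and target then stands at 13.5% beside 65.1% starting material. For isomer of the product A, the usable shares of south-west and south-east give 0.929, and the amounts at the end, 7.87% in south-west and 8.47% in south-east, stand in the ratio 0.929.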